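**Plan**

- Retrosynthesis (chain numbered C1–C17 from the vinyl terminus): the C3–O ester bond is cut first, with allylic transposition to a C1 trichloroacetimidate on a Z C2=C3 alkene; then C3–C4 (vinyl iodide plus terminal diyne); then C7–C8 (diynide plus primary triflate).
- Enabling feature: C3 is both allylic and propargylic and carries the terminal C1=C2 vinyl group. Its C–O bond can therefore arise by SN2′ attack of the acid on a linear (Z)-enediyne with the leaving group on C1. The C9–C10 oxirane, the only ring, lies six bonds from C3.
- Forward order: the oxirane is made first by asymmetric epoxidation of (E)-dec-2-en-1-ol. The chain is then joined at C7–C8, at C3–C4 and last at C3–O, where linoleic acid enters unprotected.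
- Stereochemistry: C9 and C10 (R,R, trans) come from the tartrate-controlled epoxidation. C3 (S) comes from the planar-chiral palladacycle C82H72Co2N2O6Pd2 in the last step. The two Z alkenes of the acyl chain are bought with linoleic acid.

Key step: step 9

Remark: the catalyst antipode for 3S is assigned by analogy with alkyl-substituted (Z)-allylic trichloroacetimidates (the descriptor is formally inverted against that series because the diynyl group outranks vinyl) and would be confirmed on the first run; the four purchased materials are taken as commercial.

**Route**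

Step 1
Reactants: 1 (E)-dec-2-en-1-ol
Product: 2 [(2R,3R)-3-heptyloxiran-2-yl]methanol ((2R,3R)-2,3-epoxydecan-1-ol)
Conditions: Ti(OiPr)4 (10 mol %), D-(−)-diethyl tartrate (12 mol %), t-BuOOH (in decane), 4 Å MS, CH2Cl2, −20 °C
Reagents that add atoms: tert-butyl hydroperoxide, CC(C)(C)OO
Why: Sharpless asymmetric epoxidation of a primary (E)-allylic alcohol, in which the D-(−)-tartrate complex delivers oxygen to the top face of the alkene drawn with CH2OH at the lower right, so that both oxirane carbons (later C9 and C10) become R and the trans relationship follows from the E alkene.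

Step 2
Reactants: 2 [(2R,3R)-3-heptyloxiran-2-yl]methanol
Product: 3 [(2R,3R)-3-heptyloxiran-2-yl]methyl trifluoromethanesulfonate
Conditions: Tf2O, 2,6-lutidine, CH2Cl2, −78 °C; cold aqueous work-up, used at once
Reagents that add atoms: trifluoromethanesulfonic anhydride, O=S(=O)(OS(=O)(=O)C(F)(F)F)C(F)(F)F
Why: O-sulfonylation of the primary alcohol at low temperature with a hindered base leaves the oxirane and both stereocentres untouched and provides a leaving group reactive enough for acetylide alkylation at −78 °C.

Step 3
Reactants: 3 [(2R,3R)-3-heptyloxiran-2-yl]methyl trifluoromethanesulfonate; 4 1,4-bis(trimethylsilyl)buta-1,3-diyne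
Product: 6 trimethyl{5-[(2R,3R)-3-heptyloxiran-2-yl]penta-1,3-diyn-1-yl}silane, via lithium 4-(trimethylsilyl)buta-1,3-diyn-1-ide 5 (not isolated)
Conditions: 4, MeLi·LiBr, THF, 0 °C → rt; then 3, THF/DMPU, −78 → −30 °C
Reagents that add atoms: none
Why: mono-desilylative metalation of the bis-silyl diyne by methyllithium gives a single lithium diynide, which should alkylate the primary triflate carbon by SN2 far faster than it opens the unactivated oxirane in the absence of a Lewis acid (acetylide alkylation of an epoxy triflate), so the C7–C8 bond forms without touching either stereocentre.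

Step 4
Reactants: 6 trimethyl{5-[(2R,3R)-3-heptyloxiran-2-yl]penta-1,3-diyn-1-yl}silane
Product: 7 (2R,3R)-2-heptyl-3-(penta-2,4-diyn-1-yl)oxirane
Conditions: K2CO3 (0.2 equiv), MeOH/THF, 0 °C; NH4Cl quench, kept in solution
Reagents that add atoms: none
Why: methoxide-catalysed protodesilylation of the alkynylsilane is fast at 0 °C, and the catalytic base, low temperature and short contact time should spare the skipped propargylic methylene and the oxirane, the terminal diyne being kept in solution for the next step.

Step 5
Reactants: 8 methyl propiolate
Product: 9 methyl (Z)-3-iodoprop-2-enoate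
Conditions: NaI, AcOH, 70 °C
Reagents that add atoms: sodium iodide, [Na+].[I-]
Why: conjugate addition of iodide to the ynoate followed by anti protonation (anti hydroiodination) should give the Z β-iodoacrylate as the kinetic product.

Step 6
Reactants: 9 methyl (Z)-3-iodoprop-2-enoate
Product: 10 (Z)-3-iodoprop-2-en-1-ol
Conditions: iBu2AlH (2.2 equiv), CH2Cl2, −78 → 0 °C
Reagents that add atoms: none
Why: 1,2-reduction of the conjugated ester by the aluminium hydride stops at the allylic alcohol and leaves the vinyl iodide and its Z geometry unchanged.

Step 7
Reactants: 7 (2R,3R)-2-heptyl-3-(penta-2,4-diyn-1-yl)oxirane; 10 (Z)-3-iodoprop-2-en-1-ol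
Product: 11 (Z)-8-[(2R,3R)-3-heptyloxiran-2-yl]oct-2-ene-4,6-diyn-1-ol
Conditions: Pd(PPh3)4 (5 mol %), CuI (10 mol %), iPr2NH, THF (degassed), 0 °C → rt, slow addition of 7
Reagents that add atoms: none
Why: Sonogashira coupling of a terminal alkyne with a vinyl iodide proceeds with retention of alkene geometry at room temperature, and a zerovalent palladium precatalyst under strict exclusion of oxygen should limit oxidative dimerisation of the diyne while the hydroxyl and the oxirane stay spectators as C3–C4 forms.

Step 8
Reactants: 11 (Z)-8-[(2R,3R)-3-heptyloxiran-2-yl]oct-2-ene-4,6-diyn-1-ol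
Product: 12 (Z)-8-[(2R,3R)-3-heptyloxiran-2-yl]oct-2-ene-4,6-diyn-1-yl 2,2,2-trichloroacetimidate
Conditions: Cl3CCN, DBU (10 mol %), CH2Cl2, 0 °C; filtration through Et3N-deactivated silica
Reagents that add atoms: trichloroacetonitrile, N#CC(Cl)(Cl)Cl
Why: base-catalysed addition of the primary alkoxide to the electron-poor nitrile (trichloroacetimidate formation) is fast at 0 °C, which should outrun base-induced cycloisomerisation of the (Z)-enynol, and it creates no stereocentre.

Step 9
Reactants: 12 (Z)-8-[(2R,3R)-3-heptyloxiran-2-yl]oct-2-ene-4,6-diyn-1-yl 2,2,2-trichloroacetimidate; 13 linoleic acid ((9Z,12Z)-octadeca-9,12-dienoic acid)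
Product: 14 (3S)-8-[(2R,3R)-3-heptyloxiran-2-yl]oct-1-ene-4,6-diyn-3-yl (9Z,12Z)-octadeca-9,12-dienoate (target CNP0285672.1)
Conditions: [(Rp,S)-COP-OAc]2, the di-μ-acetato-bridged palladacycle dimer C82H72Co2N2O6Pd2 built on (η4-tetraphenylcyclobutadiene)cobalt(η5-cyclopentadienyl)-(S)-4-isopropyloxazoline (2 mol %), 13 (3 equiv), CH2Cl2, 23 °C, Ar, dark
Reagents that add atoms: none
Why: Proposed new method: the imidate nitrogen of 12 binds the divalent palladium centre of the palladacycle and holds the Z C2=C3 alkene on the metal, the carboxylate of linoleic acid adds to C3 from outside on the face anti to palladium to give a six-membered C2-palladated chelate, and syn deoxypalladation then expels trichloroacetamide from C1 and releases the branched ester with the new C1=C2 vinyl group. The closest known reaction type is the palladacycle-catalysed enantioselective SN2′ esterification of alkyl-substituted (Z)-allylic trichloroacetimidates with carboxylic acids; what is new is the conjugated diyne on the alkene terminus, which makes C3 propargylic as well as allylic. No ring closes, and the oxirane and the two Z alkenes of the acyl chain are spectators. The C3 stereocentre is set by the catalyst alone, the planar-chiral cobalt-sandwich oxazoline framework selecting the alkene enantioface offered to the external carboxylate (3S expected from the Rp,S dimer by analogy with the alkyl series, the antipodal dimer giving the C3 epimer), while C9 and C10 are six bonds away and should exert no influence. The step needs branched over linear regiochemistry and one enantioface, both secured by the Z geometry and the nitrogen-templated chelate, which places palladium on C2 and leaves only C3 open to attack, a position whose propargylic character should further favour C–O bond formation. The near-neutral conditions at ambient temperature, free of hydride and of zerovalent palladium species, should spare the oxirane, the skipped diene and the easily ionised product ester, and the diyne is expected to compete poorly for the metal against the chelating imidate.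

**Compound list**

1 | (E)-dec-2-en-1-ol | OC/C=C/CCCCCCC | starting material
2 | [(2R,3R)-3-heptyloxiran-2-yl]methanol | OC[C@H]1O[C@@H]1CCCCCCC | intermediate
3 | [(2R,3R)-3-heptyloxiran-2-yl]methyl trifluoromethanesulfonate | O=S(=O)(OC[C@H]1O[C@@H]1CCCCCCC)C(F)(F)F | intermediate
4 | 1,4-bis(trimethylsilyl)buta-1,3-diyne | C[Si](C)(C)C#CC#C[Si](C)(C)C | starting material
5 | lithium 4-(trimethylsilyl)buta-1,3-diyn-1-ide | [Li+].[C-]#CC#C[Si](C)(C)C | intermediate
6 | trimethyl{5-[(2R,3R)-3-heptyloxiran-2-yl]penta-1,3-diyn-1-yl}silane | C[Si](C)(C)C#CC#CC[C@H]1O[C@@H]1CCCCCCC | intermediate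
7 | (2R,3R)-2-heptyl-3-(penta-2,4-diyn-1-yl)oxirane | C#CC#CC[C@H]1O[C@@H]1CCCCCCC | intermediate
8 | methyl propiolate | COC(=O)C#C | starting material
9 | methyl (Z)-3-iodoprop-2-enoate | COC(=O)/C=C\I | intermediate
10 | (Z)-3-iodoprop-2-en-1-ol | OC/C=C\I | intermediate
11 | (Z)-8-[(2R,3R)-3-heptyloxiran-2-yl]oct-2-ene-4,6-diyn-1-ol | OC/C=C\C#CC#CC[C@H]1O[C@@H]1CCCCCCC | intermediate
12 | (Z)-8-[(2R,3R)-3-heptyloxiran-2-yl]oct-2-ene-4,6-diyn-1-yl 2,2,2-trichloroacetimidate | N=C(OC/C=C\C#CC#CC[C@H]1O[C@@H]1CCCCCCC)C(Cl)(Cl)Cl | intermediate
13 | linoleic acid ((9Z,12Z)-octadeca-9,12-dienoic acid) | OC(=O)CCCCCCC/C=C\C/C=C\CCCCC | starting material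
14 | (3S)-8-[(2R,3R)-3-heptyloxiran-2-yl]oct-1-ene-4,6-diyn-3-yl (9Z,12Z)-octadeca-9,12-dienoate | C=C[C@@H](C#CC#CC[C@H]1O[C@@H]1CCCCCCC)OC(=O)CCCCCCC/C=C\C/C=C\CCCCC | target

**Step count**

Total step count: 9 steps. Longest linear sequence: 7 steps (steps 1, 2, 3, 4, 7, 8, 9 from (E)-dec-2-en-1-ol); steps 5 and 6 form the short branch to the vinyl iodide.

**Steps most likely to fail**

1. Step 9 (the proposed new method). The divalent palladium centre may be sequestered by the conjugated diyne, or oxypalladation of the electron-poor enyne alkene may be too slow. In that case sigmatropic rearrangement of the imidate to the allylic trichloroacetamide, linear substitution or poor facial selectivity could take over, and the doubly activated product ester may ionise on the catalyst.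

   The fallback uses known chemistry only, sets out from triflate 3 and comes back to the route at the target 14. Alkylation of 3 with lithium (trimethylsilyl)acetylide (from ethynyltrimethylsilane and n-BuLi, THF, −78 °C) would give trimethyl{3-[(2R,3R)-3-heptyloxiran-2-yl]prop-1-yn-1-yl}silane F1. Bromodesilylation with N-bromosuccinimide and catalytic AgNO3 in acetone would give (2R,3R)-2-(3-bromoprop-2-yn-1-yl)-3-heptyloxirane F2. Cadiot–Chodkiewicz coupling of F2 (CuCl cat., NH2OH·HCl, aqueous EtNH2, MeOH, 0 °C) with (S)-pent-1-en-4-yn-3-ol F3, secured from the commercial racemate by lipase-catalysed kinetic resolution, would give (3S)-8-[(2R,3R)-3-heptyloxiran-2-yl]oct-1-ene-4,6-diyn-3-ol F4 with C3 already in place. Steglich esterification of F4 with linoleic acid 13 (DCC, DMAP cat., CH2Cl2, 0 °C) would then give 14. Here C3 comes from the resolved carbinol instead of from the catalyst.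

2. Step 3. The diynide may attack the oxirane instead of the triflate carbon, the triflate may decompose before coupling, or desilylation of 4 may go twice and lead to double alkylation.

   The fallback sets out from alcohol 1, uses the diynide 5 generated as in step 3, and comes back to the route at silyl diyne 6, so that steps 1 and 2 are no longer needed. Appel bromination of 1 (CBr4, PPh3, CH2Cl2, 0 °C) would give (E)-1-bromodec-2-ene F5. Coupling of F5 with 5 under CuBr·SMe2 catalysis (THF, −78 → 0 °C), by SN2 at the primary allylic carbon, would give trimethyl[(E)-tetradec-6-ene-1,3-diyn-1-yl]silane F6. Shi asymmetric epoxidation of the isolated E alkene of F6 with the D-fructose-derived ketone (1,2:4,5-di-O-isopropylidene-β-D-erythro-2,3-hexodiulo-2,6-pyranose) and KHSO5 (as 2KHSO5·KHSO4·K2SO4) at buffered pH, 0 °C, would then give 6. The R,R oxirane is expected from the spiro transition-state model, the diyne being inert to the dioxirane. The oxirane is thus formed after the C7–C8 bond, not before it.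

3. Step 7. The terminal diyne 7 may dimerise oxidatively or decompose under the copper and amine conditions, and the (Z)-enynol product may cycloisomerise under base or metal catalysis.

   The fallback sets out from silyl diyne 6 and comes back to the route at enediynol 11, bypassing the free terminal diyne and step 4. Silicon-to-tin exchange on 6 with (Bu3Sn)2O and catalytic Bu4NF (THF, 60 °C) would give tributyl{5-[(2R,3R)-3-heptyloxiran-2-yl]penta-1,3-diyn-1-yl}stannane F7. Stille coupling of F7 with vinyl iodide 10 (PdCl2(MeCN)2 cat., DMF, rt), which needs neither copper nor amine and retains the Z geometry, would give 11.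

**Further compounds**

F1 | step 9 | trimethyl{3-[(2R,3R)-3-heptyloxiran-2-yl]prop-1-yn-1-yl}silane | C[Si](C)(C)C#CC[C@H]1O[C@@H]1CCCCCCC
F2 | step 9 | (2R,3R)-2-(3-bromoprop-2-yn-1-yl)-3-heptyloxirane | BrC#CC[C@H]1O[C@@H]1CCCCCCC
F3 | step 9 | (S)-pent-1-en-4-yn-3-ol | C=C[C@@H](C#C)O
F4 | step 9 | (3S)-8-[(2R,3R)-3-heptyloxiran-2-yl]oct-1-ene-4,6-diyn-3-ol | C=C[C@@H](C#CC#CC[C@H]1O[C@@H]1CCCCCCC)O
F5 | step 3 | (E)-1-bromodec-2-ene | BrC/C=C/CCCCCCC
F6 | step 3 | trimethyl[(E)-tetradec-6-ene-1,3-diyn-1-yl]silane | C[Si](C)(C)C#CC#CC/C=C/CCCCCCC
F7 | step 7 | tributyl{5-[(2R,3R)-3-heptyloxiran-2-yl]penta-1,3-diyn-1-yl}stannane | CCCC[Sn](CCCC)(CCCC)C#CC#CC[C@H]1O[C@@H]1CCCCCCC
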